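## Retrosynthetic overview

1. Structural feature: the bond C2–C1' (ring C to ring B) and its counterpart in the second half (ring C' to ring B') both lie ortho to the B–B' biaryl bond. Each leads into the same C2–C3–C4–ring A chain with a 3R carbinol, so the target is one biaryl plus two copies of one chiral three-carbon block.
2. Rings C and C' are opened at O1–C2 (Mitsunobu, inversion) to erythro (2S,3R) carbinols, which come from a bis(aryl ketone) by chelation-controlled reduction. C3–O is therefore carried as a benzyl ether: a silyl ether would leave only the Felkin–Anh path, which gives the threo carbinol and hence the 2,3-trans series.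
3. Both C2–C1' bonds are cut at once, giving a 2,2'-dilithio pentabenzyloxybiaryl and two equivalents of an (R)-2-benzyloxy N-methoxy-N-methyl amide.
4. Amide: the C4–C4a bond is made by CuI-catalysed opening of methyl (R)-glycidate with the ring A arylmagnesium, so C3 is bought. Biaryl: iodide-selective Negishi coupling of two bromoiodoarenes, then methyl-to-benzyl exchange.
5. Ring order: A, A', B and B' are bought as arenes; C and C' close last and together in step 16.

Key step: step 13

Assumption: the target string fixes 2R,3R in both flavan units and leaves the biaryl axis open, so the axis is not controlled. If the diketone from the key step exists as two stable atropisomers, they are separated by chromatography at that stage and each is carried on in the same way.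

## Route

Step 1
Reactants: 1 5-bromo-1,2,3-trimethoxybenzene
Product: 2 1-bromo-2-iodo-3,4,5-trimethoxybenzene
Conditions: NIS (1.1 equiv), TFA (0.3 equiv), MeCN, rt, dark
Reagents that add atoms: N-iodosuccinimide, O=C1CCC(=O)N1I
Why: Electrophilic aromatic iodination; the two free positions are equivalent (each ortho to Br, ortho to one OMe and para to another), so only one monoiodide can form.

Step 2
Reactants: 3 4-bromo-1,2-dimethoxybenzene
Product: 4 1-bromo-2-iodo-4,5-dimethoxybenzene
Conditions: NIS (1.1 equiv), TFA (0.3 equiv), MeCN, rt, dark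
Reagents that add atoms: N-iodosuccinimide, O=C1CCC(=O)N1I
Why: Electrophilic aromatic iodination of a 4-substituted veratrole goes para to the C2 methoxy group, which is the position next to bromine.

Step 3
Reactants: 2 1-bromo-2-iodo-3,4,5-trimethoxybenzene; 4 1-bromo-2-iodo-4,5-dimethoxybenzene
Product: 7 2,2'-dibromo-4,4',5,5',6-pentamethoxybiphenyl, via arylmagnesium chloride 5 (not isolated), via arylzinc chloride 6 (not isolated)
Conditions: 2, iPrMgCl (1.05 equiv), THF, −40 °C; ZnCl2 (1.1 equiv), −40 °C to rt; 4 (0.95 equiv), Pd(PPh3)4 (5 mol %), THF, 50 °C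
Reagents that add atoms: none
Why: Iodine–magnesium exchange is faster than bromine exchange, and the cold ortho-bromo arylmagnesium is moved to zinc before it can lose MgBrCl; in the Negishi coupling zerovalent palladium then inserts into the C–I bond of 4 well ahead of any C–Br bond, which places both bromines unambiguously.

Step 4
Reactants: 7 2,2'-dibromo-4,4',5,5',6-pentamethoxybiphenyl
Product: 8 2,2'-dibromobiphenyl-4,4',5,5',6-pentaol
Conditions: BBr3 (7 equiv), CH2Cl2, −78 °C to rt; then H2O, 0 °C
Reagents that add atoms: none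
Why: Lewis-acid cleavage of aryl methyl ethers with BBr3 leaves the aryl bromides untouched, and the air-sensitive pentaol is used at once.

Step 5
Reactants: 8 2,2'-dibromobiphenyl-4,4',5,5',6-pentaol
Product: 9 2,2'-dibromo-4,4',5,5',6-pentakis(benzyloxy)biphenyl
Conditions: BnBr (6 equiv), K2CO3 (7 equiv), DMF, 60 °C, argon
Reagents that add atoms: benzyl bromide, BrCc1ccccc1
Why: Williamson etherification of catechol and pyrogallol phenoxides; O-alkylation dominates for these rings, and unactivated aryl bromides do not react with phenoxide under these conditions.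

Step 6
Reactants: 10 phloroglucinol
Product: 11 1,3,5-tris(benzyloxy)benzene
Conditions: BnBr (3.3 equiv), K2CO3 (4 equiv), DMF, rt to 60 °C
Reagents that add atoms: benzyl bromide, BrCc1ccccc1
Why: Williamson etherification; the C-benzylated side products typical of phloroglucinol are removed by crystallisation of the symmetric triether.

Step 7
Reactants: 11 1,3,5-tris(benzyloxy)benzene
Product: 12 3,5-bis(benzyloxy)phenol
Conditions: EtSH (1.3 equiv), NaH (1.2 equiv), DMF, 130 °C; then 1 M HCl
Reagents that add atoms: none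
Why: SN2 dealkylation by the soft thiolate at one benzylic CH2; the phenoxide formed makes the ring a much poorer leaving group for a second cleavage, so the reaction should stop at the monophenol.

Step 8
Reactants: 12 3,5-bis(benzyloxy)phenol
Product: 13 3,5-bis(benzyloxy)-2-iodophenol
Conditions: NIS (1.0 equiv), DMF, 0 °C, dark
Reagents that add atoms: N-iodosuccinimide, O=C1CCC(=O)N1I
Why: Electrophilic iodination should favour C2 (ortho to OH, para to OBn), which occurs twice and is less crowded than C4 between two benzyloxy groups; any 4-iodo isomer is removed by chromatography.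

Step 9
Reactants: 13 3,5-bis(benzyloxy)-2-iodophenol
Product: 14 1-(allyloxy)-3,5-bis(benzyloxy)-2-iodobenzene
Conditions: allyl bromide (1.3 equiv), K2CO3 (2 equiv), acetone, 50 °C
Reagents that add atoms: allyl bromide, C=CCBr
Why: Williamson etherification far below the temperature of a Claisen rearrangement marks the future O1 with a group that is removable under neutral conditions beside benzyl ethers.

Step 10
Reactants: 14 1-(allyloxy)-3,5-bis(benzyloxy)-2-iodobenzene; 15 methyl (R)-glycidate
Product: 17 methyl (R)-3-[2-(allyloxy)-4,6-bis(benzyloxy)phenyl]-2-hydroxypropanoate, via ring A arylmagnesium chloride 16 (not isolated)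
Conditions: 14, iPrMgCl·LiCl (1.1 equiv), THF, −20 to 0 °C; CuI (10 mol %), −40 °C; 15 (0.9 equiv), −40 to −10 °C; sat. aq. NH4Cl
Reagents that add atoms: none
Why: Iodine–magnesium exchange followed by copper-catalysed epoxide opening at the unsubstituted CH2 of the glycidate forms C4–C4a; the C–O bond at the stereocentre is not touched, so the R configuration passes unchanged into C3, and the low temperature spares the ester and the allyl ether.

Step 11
Reactants: 17 methyl (R)-3-[2-(allyloxy)-4,6-bis(benzyloxy)phenyl]-2-hydroxypropanoate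
Product: 18 methyl (R)-3-[2-(allyloxy)-4,6-bis(benzyloxy)phenyl]-2-(benzyloxy)propanoate
Conditions: BnBr (2 equiv), Ag2O (1.5 equiv), 4 Å MS, CH2Cl2, rt, dark
Reagents that add atoms: benzyl bromide, BrCc1ccccc1
Why: Silver-oxide-mediated O-alkylation of an alpha-hydroxy ester needs no strong base, so C3 should not racemise, and it generates no free benzyl cation that could attack the electron-rich ring A.

Step 12
Reactants: 18 methyl (R)-3-[2-(allyloxy)-4,6-bis(benzyloxy)phenyl]-2-(benzyloxy)propanoate
Product: 19 (R)-3-[2-(allyloxy)-4,6-bis(benzyloxy)phenyl]-2-(benzyloxy)-N-methoxy-N-methylpropanamide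
Conditions: MeNHOMe·HCl (2 equiv), iPrMgCl (4 equiv), THF, −20 to 0 °C; sat. aq. NH4Cl
Reagents that add atoms: N,O-dimethylhydroxylamine hydrochloride, CNOC.Cl
Why: Aminolysis of the ester by the magnesium amide made in the flask (Weinreb amide formation) is fast at low temperature and should leave the alpha-alkoxy centre intact.

Step 13
Reactants: 9 2,2'-dibromo-4,4',5,5',6-pentakis(benzyloxy)biphenyl; 19 (R)-3-[2-(allyloxy)-4,6-bis(benzyloxy)phenyl]-2-(benzyloxy)-N-methoxy-N-methylpropanamide (two equivalents enter)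
Product: 22 (2R,2'R)-1,1'-[4,4',5,5',6-pentakis(benzyloxy)biphenyl-2,2'-diyl]bis{3-[2-(allyloxy)-4,6-bis(benzyloxy)phenyl]-2-(benzyloxy)propan-1-one}, via 2,2'-dilithiobiaryl 20 (not isolated), via bis(lithium hemiaminal alkoxide) 21 (not isolated)
Conditions: 9, tBuLi (4.1 equiv), THF–Et2O, −78 °C; 19 (2.3 equiv), THF, −78 to −40 °C; sat. aq. NH4Cl at −40 °C
Reagents that add atoms: none
Why: Each C–Br bond undergoes bromine–lithium exchange (a second equivalent of tBuLi per bromide destroys the tBuBr formed), and each aryllithium of 20 then adds to the carbonyl of one molecule of 19, forming both C2–C1' bonds. The closest known reaction type is the Weinreb ketone synthesis with aryllithiums, and 2,2'-dilithiobiphenyls are established double nucleophiles. No ring closes and no stereocentre is created in 22; both C3 centres come unchanged from 15. The five-membered O–Li–OMe chelate keeps each adduct in 21 tetrahedral until the cold quench, so no ketone exists while a neighbouring aryllithium is still alive, which excludes over-addition and closure to a 9-fluorenol. The step needs addition to outrun proton transfer from C3–H and from the benzylic OCH2 groups, and the low temperature, the slim C3 benzyl ether (less hindering than a silyl ether and able to guide lithium to the carbonyl) and a slight excess of 19 serve this. The biaryl axis is not controlled here.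

Step 14
Reactants: 22 the bis(alpha-benzyloxy ketone)
Product: 23 (1S,1'S,2R,2'R)-1,1'-[4,4',5,5',6-pentakis(benzyloxy)biphenyl-2,2'-diyl]bis{3-[2-(allyloxy)-4,6-bis(benzyloxy)phenyl]-2-(benzyloxy)propan-1-ol} (flavan numbering: 2S,3R, erythro, in both halves)
Conditions: Zn(BH4)2 (3 equiv, Et2O stock solution), CH2Cl2–Et2O, −40 to 0 °C; then H2O
Reagents that add atoms: none
Why: Chelation-controlled reduction of an alpha-alkoxy ketone: zinc ties the C2 carbonyl oxygen and the C3 benzyloxy oxygen into a five-membered Cram chelate and hydride enters from the face bearing C3–H, which sets 2S (erythro to 3R) in each half, while the allyl ethers are not hydroborated at this temperature.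

Step 15
Reactants: 23 the erythro,erythro diol bis(allyl ether)
Product: 24 the corresponding bis(phenol): (1S,1'S,2R,2'R)-1,1'-[4,4',5,5',6-pentakis(benzyloxy)biphenyl-2,2'-diyl]bis{3-[4,6-bis(benzyloxy)-2-hydroxyphenyl]-2-(benzyloxy)propan-1-ol}
Conditions: Pd(PPh3)4 (10 mol %), morpholine (10 equiv), THF, rt
Reagents that add atoms: none
Why: Tsuji–Trost-type deallylation: zerovalent palladium ionises the allyl aryl ether and morpholine captures the allyl unit, under non-acidic conditions that cannot ionise the electron-rich benzylic carbinols or disturb the benzyl ethers.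

Step 16
Reactants: 24 the bis(phenol) diol
Product: 25 undeca-O-benzyl degalloyl theasinensin F (2R,3R in both flavan units)
Conditions: PPh3 (4 equiv), DIAD (4 equiv), toluene (0.005 M), 0 °C to rt
Reagents that add atoms: none
Why: Double intramolecular Mitsunobu etherification: phosphonium activation of each C2 hydroxyl and 6-exo-tet SN2 attack by the ring A phenoxide invert 2S to 2R and close the 2,3-cis pyran rings C and C', with the electron-withdrawing C3 benzyloxy group and the non-polar solvent holding back ionisation to a benzylic cation.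

Step 17
Reactants: 25 undeca-O-benzyl degalloyl theasinensin F
Product: 26 degalloyl theasinensin F
Conditions: H2 (1 atm), Pd(OH)2/C, THF–MeOH, rt; filtration and concentration under argon
Reagents that add atoms: none
Why: Catalytic hydrogenolysis removes all eleven benzyl ethers, including the two at C3–O, under neutral conditions that are standard for benzylated flavan-3-ols and leave the cyclic O1–C2 bond and all four stereocentres intact.

## Compound list

1 | 5-bromo-1,2,3-trimethoxybenzene | COc1cc(Br)cc(OC)c1OC | starting material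
2 | 1-bromo-2-iodo-3,4,5-trimethoxybenzene | COc1cc(Br)c(I)c(OC)c1OC | intermediate
3 | 4-bromo-1,2-dimethoxybenzene | COc1ccc(Br)cc1OC | starting material
4 | 1-bromo-2-iodo-4,5-dimethoxybenzene | COc1cc(Br)c(I)cc1OC | intermediate
5 | (6-bromo-2,3,4-trimethoxyphenyl)magnesium chloride | COc1cc(Br)c([Mg]Cl)c(OC)c1OC | intermediate
6 | (6-bromo-2,3,4-trimethoxyphenyl)zinc chloride | COc1cc(Br)c([Zn]Cl)c(OC)c1OC | intermediate
7 | 2,2'-dibromo-4,4',5,5',6-pentamethoxybiphenyl | Brc1cc(OC)c(OC)cc1-c1c(Br)cc(OC)c(OC)c1OC | intermediate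
8 | 2,2'-dibromobiphenyl-4,4',5,5',6-pentaol | Brc1cc(O)c(O)cc1-c1c(Br)cc(O)c(O)c1O | intermediate
9 | 2,2'-dibromo-4,4',5,5',6-pentakis(benzyloxy)biphenyl | Brc1cc(OCc7ccccc7)c(OCc7ccccc7)cc1-c1c(Br)cc(OCc7ccccc7)c(OCc7ccccc7)c1OCc7ccccc7 | intermediate
10 | phloroglucinol | Oc1cc(O)cc(O)c1 | starting material
11 | 1,3,5-tris(benzyloxy)benzene | c1(OCc7ccccc7)cc(OCc7ccccc7)cc(OCc7ccccc7)c1 | intermediate
12 | 3,5-bis(benzyloxy)phenol | Oc1cc(OCc7ccccc7)cc(OCc7ccccc7)c1 | intermediate
13 | 3,5-bis(benzyloxy)-2-iodophenol | Oc1cc(OCc7ccccc7)cc(OCc7ccccc7)c1I | intermediate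
14 | 1-(allyloxy)-3,5-bis(benzyloxy)-2-iodobenzene | C=CCOc1cc(OCc7ccccc7)cc(OCc7ccccc7)c1I | intermediate
15 | methyl (R)-glycidate | COC(=O)[C@H]1CO1 | starting material
16 | [2-(allyloxy)-4,6-bis(benzyloxy)phenyl]magnesium chloride | C=CCOc1cc(OCc7ccccc7)cc(OCc7ccccc7)c1[Mg]Cl | intermediate
17 | methyl (R)-3-[2-(allyloxy)-4,6-bis(benzyloxy)phenyl]-2-hydroxypropanoate | COC(=O)[C@H](O)Cc1c(OCC=C)cc(OCc7ccccc7)cc1OCc7ccccc7 | intermediate
18 | methyl (R)-3-[2-(allyloxy)-4,6-bis(benzyloxy)phenyl]-2-(benzyloxy)propanoate | COC(=O)[C@H](OCc7ccccc7)Cc1c(OCC=C)cc(OCc7ccccc7)cc1OCc7ccccc7 | intermediate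
19 | (R)-3-[2-(allyloxy)-4,6-bis(benzyloxy)phenyl]-2-(benzyloxy)-N-methoxy-N-methylpropanamide | CON(C)C(=O)[C@H](OCc7ccccc7)Cc1c(OCC=C)cc(OCc7ccccc7)cc1OCc7ccccc7 | intermediate
20 | 2,2'-dilithio-4,4',5,5',6-pentakis(benzyloxy)biphenyl | [Li]c1cc(OCc7ccccc7)c(OCc7ccccc7)cc1-c1c([Li])cc(OCc7ccccc7)c(OCc7ccccc7)c1OCc7ccccc7 | intermediate
21 | bis(lithium hemiaminal alkoxide), double tetrahedral adduct of 20 and 19 (hemiaminal carbons undefined, both C3 R) | [Li]OC(N(C)OC)(c1cc(OCc7ccccc7)c(OCc7ccccc7)cc1-c1c(C(O[Li])(N(C)OC)[C@H](OCc7ccccc7)Cc2c(OCC=C)cc(OCc7ccccc7)cc2OCc7ccccc7)cc(OCc7ccccc7)c(OCc7ccccc7)c1OCc7ccccc7)[C@H](OCc7ccccc7)Cc1c(OCC=C)cc(OCc7ccccc7)cc1OCc7ccccc7 | intermediate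
22 | bis(alpha-benzyloxy ketone), (2R,2'R) | O=C(c1cc(OCc7ccccc7)c(OCc7ccccc7)cc1-c1c(C(=O)[C@H](OCc7ccccc7)Cc2c(OCC=C)cc(OCc7ccccc7)cc2OCc7ccccc7)cc(OCc7ccccc7)c(OCc7ccccc7)c1OCc7ccccc7)[C@H](OCc7ccccc7)Cc1c(OCC=C)cc(OCc7ccccc7)cc1OCc7ccccc7 | intermediate
23 | erythro,erythro diol bis(allyl ether), (1S,1'S,2R,2'R) | O[C@@H](c1cc(OCc7ccccc7)c(OCc7ccccc7)cc1-c1c([C@H](O)[C@H](OCc7ccccc7)Cc2c(OCC=C)cc(OCc7ccccc7)cc2OCc7ccccc7)cc(OCc7ccccc7)c(OCc7ccccc7)c1OCc7ccccc7)[C@H](OCc7ccccc7)Cc1c(OCC=C)cc(OCc7ccccc7)cc1OCc7ccccc7 | intermediate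
24 | erythro,erythro diol bis(phenol), (1S,1'S,2R,2'R) | O[C@@H](c1cc(OCc7ccccc7)c(OCc7ccccc7)cc1-c1c([C@H](O)[C@H](OCc7ccccc7)Cc2c(O)cc(OCc7ccccc7)cc2OCc7ccccc7)cc(OCc7ccccc7)c(OCc7ccccc7)c1OCc7ccccc7)[C@H](OCc7ccccc7)Cc1c(O)cc(OCc7ccccc7)cc1OCc7ccccc7 | intermediate
25 | undeca-O-benzyl degalloyl theasinensin F, (2R,3R) in both units | C(c7ccccc7)Oc1cc(OCc7ccccc7)c2c(c1)O[C@H](c1cc(OCc7ccccc7)c(OCc7ccccc7)cc1-c1c([C@H]3Oc4cc(OCc7ccccc7)cc(OCc7ccccc7)c4C[C@H]3OCc7ccccc7)cc(OCc7ccccc7)c(OCc7ccccc7)c1OCc7ccccc7)[C@H](OCc7ccccc7)C2 | intermediate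
26 | degalloyl theasinensin F | Oc1cc(O)c2c(c1)O[C@H](c1cc(O)c(O)cc1-c1c([C@H]3Oc4cc(O)cc(O)c4C[C@H]3O)cc(O)c(O)c1O)[C@H](O)C2 | target

## Counts

Total step count: 17.
Longest linear sequence: 12 steps (phloroglucinol 10, steps 6–17).

## Steps most likely to fail

**1. Step 13 (key step).** The second aryllithium is crowded by the first tetrahedral adduct. It may be protonated (enolisation of the amide at C3–H, or lithium–hydrogen exchange at a benzylic OCH2), or it may trigger base-induced loss of the N-methoxy group faster than it adds. In either case the union stops after one acylation.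

The fallback replaces acyl transfer by carbonyl addition followed by oxidation, and it sets out from 19 and 9. iBu2AlH (THF, −78 °C) reduces 19 to (R)-3-[2-(allyloxy)-4,6-bis(benzyloxy)phenyl]-2-(benzyloxy)propanal F1. Dilithiobiaryl 20, made from 9 as in step 13, adds at −78 °C to two equivalents of this smaller and more electrophilic partner to give the C2-epimeric bis(carbinol) F2. Dess–Martin periodinane (NaHCO3, CH2Cl2) oxidises both carbinols, and the route is rejoined at 22.

**2. Step 16.** The activated C2 centres are para-alkoxybenzylic and flanked by the biaryl. Ionisation to a benzylic cation (loss of stereochemical integrity, drift to the 2,3-trans ring), elimination towards C3, or failure of the crowded hydroxyl to be activated may each compete with the SN2 closure, and the closure has to succeed twice.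

The fallback closes the pyran rings at O1–C8a instead of O1–C2, so that C2 is not a reaction centre and needs retention. It sets out from 22. Pd(PPh3)4 and morpholine (THF, rt) free the phenols to give the bis(phenol) diketone F3. PhNTf2 and Cs2CO3 (DMF, rt) convert them into the bis(aryl triflate) diketone F4. LiBH(sBu)3 (THF, −78 °C) reduces both ketones along the polar Felkin–Anh path to the threo (2R,3R) diol bis(triflate) F5. Intramolecular Buchwald–Hartwig etherification (Pd(OAc)2, 2-(di-tert-butylphosphino)-1,1'-binaphthyl, Cs2CO3, toluene, 70 °C) joins each C2 oxygen to C8a with retention, and the route is rejoined at 25.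

**3. Step 14.** Facial selectivity may be poor if the twisted, crowded aryl ketones do not hold the zinc chelate, if the many other ether oxygens compete for zinc, or if the biaryl axis overrides the bias from C3. The selectivity has to be delivered at two centres.

The fallback uses the intrinsic non-chelation bias and then inverts, and it sets out from 22. LiBH(sBu)3 (THF, −78 °C) gives the threo (2R,3R) diol bis(allyl ether) F6. Mitsunobu esterification with 4-nitrobenzoic acid (PPh3, DIAD, toluene, 0 °C to rt) inverts both carbinols to the erythro bis(4-nitrobenzoate) F7. K2CO3 in MeOH–THF cleaves the esters, and the route is rejoined at 23.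

## Further compounds

F1 | step 13 | (R)-3-[2-(allyloxy)-4,6-bis(benzyloxy)phenyl]-2-(benzyloxy)propanal | O=C[C@H](OCc7ccccc7)Cc1c(OCC=C)cc(OCc7ccccc7)cc1OCc7ccccc7
F2 | step 13 | C2-epimeric bis(carbinol), both C3 R, carbinol centres undefined | OC(c1cc(OCc7ccccc7)c(OCc7ccccc7)cc1-c1c(C(O)[C@H](OCc7ccccc7)Cc2c(OCC=C)cc(OCc7ccccc7)cc2OCc7ccccc7)cc(OCc7ccccc7)c(OCc7ccccc7)c1OCc7ccccc7)[C@H](OCc7ccccc7)Cc1c(OCC=C)cc(OCc7ccccc7)cc1OCc7ccccc7
F3 | step 16 | bis(phenol) diketone, (2R,2'R) | O=C(c1cc(OCc7ccccc7)c(OCc7ccccc7)cc1-c1c(C(=O)[C@H](OCc7ccccc7)Cc2c(O)cc(OCc7ccccc7)cc2OCc7ccccc7)cc(OCc7ccccc7)c(OCc7ccccc7)c1OCc7ccccc7)[C@H](OCc7ccccc7)Cc1c(O)cc(OCc7ccccc7)cc1OCc7ccccc7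
F4 | step 16 | bis(aryl triflate) diketone, (2R,2'R) | O=C(c1cc(OCc7ccccc7)c(OCc7ccccc7)cc1-c1c(C(=O)[C@H](OCc7ccccc7)Cc2c(OS(=O)(=O)C(F)(F)F)cc(OCc7ccccc7)cc2OCc7ccccc7)cc(OCc7ccccc7)c(OCc7ccccc7)c1OCc7ccccc7)[C@H](OCc7ccccc7)Cc1c(OS(=O)(=O)C(F)(F)F)cc(OCc7ccccc7)cc1OCc7ccccc7
F5 | step 16 | threo diol bis(triflate), flavan numbering 2R,3R in both halves | O[C@H](c1cc(OCc7ccccc7)c(OCc7ccccc7)cc1-c1c([C@@H](O)[C@H](OCc7ccccc7)Cc2c(OS(=O)(=O)C(F)(F)F)cc(OCc7ccccc7)cc2OCc7ccccc7)cc(OCc7ccccc7)c(OCc7ccccc7)c1OCc7ccccc7)[C@H](OCc7ccccc7)Cc1c(OS(=O)(=O)C(F)(F)F)cc(OCc7ccccc7)cc1OCc7ccccc7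
F6 | step 14 | threo diol bis(allyl ether), flavan numbering 2R,3R in both halves | O[C@H](c1cc(OCc7ccccc7)c(OCc7ccccc7)cc1-c1c([C@@H](O)[C@H](OCc7ccccc7)Cc2c(OCC=C)cc(OCc7ccccc7)cc2OCc7ccccc7)cc(OCc7ccccc7)c(OCc7ccccc7)c1OCc7ccccc7)[C@H](OCc7ccccc7)Cc1c(OCC=C)cc(OCc7ccccc7)cc1OCc7ccccc7
F7 | step 14 | erythro bis(4-nitrobenzoate), flavan numbering 2S,3R in both halves | O=C(c8ccc(cc8)[N+](=O)[O-])O[C@@H](c1cc(OCc7ccccc7)c(OCc7ccccc7)cc1-c1c([C@H](OC(=O)c8ccc(cc8)[N+](=O)[O-])[C@H](OCc7ccccc7)Cc2c(OCC=C)cc(OCc7ccccc7)cc2OCc7ccccc7)cc(OCc7ccccc7)c(OCc7ccccc7)c1OCc7ccccc7)[C@H](OCc7ccccc7)Cc1c(OCC=C)cc(OCc7ccccc7)cc1OCc7ccccc7
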